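**Retrosynthetic overview**

1. The target is coumarin A (6-hydroxy-7-methoxy-2H-chromen-2-one) joined through its C3 oxygen to C7' of coumarin B (primed atoms). The last disconnections are the O-benzyl group on C6 and the pyranone of B (C3'=C4' by Wittig reaction, O1'-C2' by lactonisation), which lead back to a 4-aryloxysalicylaldehyde 19.
2. The strategy rests on the benzene ring of B: it carries oxygens on C7' and C8a' (meta to each other) and the carbon C4a' para to C7' and ortho to C8a'. This is the pattern left by a 1,1,3-trioxygenated butadiene and propynal after cycloaddition (bonds C5'-C6' and C4a'-C8a') and loss of methanol, with the ether oxygen already on C3 of the diene.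
3. The diene 14 is the silyl ketene acetal of crotonate 13, which is the conjugate adduct of the enol oxygen of 3-hydroxycoumarin 11 to methyl but-2-ynoate. The diaryl ether is therefore never made by O-arylation.
4. Compound 11 comes from O-benzylvanillin by Baeyer-Villiger oxidation, ortho-formylation, azlactone condensation with N-acetylglycine and enamide hydrolysis.
5. Order of ring formation: benzene of A (purchased), pyranone of A (step 3), benzene of B (step 8), pyranone of B (step 9).

Key step: step 8

Remark: the ketene acetal geometry of diene 14 disappears on aromatisation, so either isomer serves; the Z isomer expected from carbonyl-directed deprotonation is drawn.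

**Route**

Step 1
Reactants: 1 4-(benzyloxy)-3-methoxybenzaldehyde
Product: 3 4-(benzyloxy)-3-methoxyphenol, via aryl formate 2 (not isolated)
Conditions: mCPBA, CH2Cl2, 0 °C to rt; then K2CO3 (cat.), MeOH, rt
Reagents that add atoms: 3-chloroperoxybenzoic acid (mCPBA), O=C(OO)c1cccc(Cl)c1
Why: Baeyer-Villiger oxidation of an electron-rich benzaldehyde (Dakin-type sequence): the alkoxy-substituted aryl group migrates in the Criegee intermediate to give formate 2, and carbonate-catalysed methanolysis then frees the phenol without touching the benzyl ether.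

Step 2
Reactants: 3 4-(benzyloxy)-3-methoxyphenol
Product: 5 5-(benzyloxy)-2-hydroxy-4-methoxybenzaldehyde, via salicyl alcohol 4 (not isolated)
Conditions: (CH2O)n, MgCl2, Et3N, MeCN, reflux
Reagents that add atoms: paraformaldehyde (as formaldehyde), C=O
Why: Magnesium-mediated ortho-formylation (Casnati-Skattebøl reaction): the magnesium phenoxide delivers formaldehyde only to an ortho carbon, the open C6 (para to OMe) is preferred over the position flanked by two oxygens, and the alkoxide of 4 is oxidised by a second formaldehyde in an Oppenauer-type hydride transfer.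

Step 3
Reactants: 5 5-(benzyloxy)-2-hydroxy-4-methoxybenzaldehyde; 6 N-acetylglycine
Product: 9 N-[6-(benzyloxy)-7-methoxy-2-oxo-2H-chromen-3-yl]acetamide, via 2-methyloxazol-5(4H)-one 7 (not isolated), via arylidene azlactone 8 (not isolated)
Conditions: Ac2O, NaOAc, 110 °C
Reagents that add atoms: none
Why: Erlenmeyer-Plöchl azlactone condensation followed by Perkin-type lactonisation: Ac2O cyclodehydrates 6 to oxazolone 7, whose C4 condenses with the aldehyde to give 8, and after equilibration of the alkene geometry in the hot acetate medium the ortho phenol opens the azlactone carbonyl, closing the pyranone of A and leaving the nitrogen as the 3-acetamido group.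

Step 4
Reactants: 9 N-[6-(benzyloxy)-7-methoxy-2-oxo-2H-chromen-3-yl]acetamide
Product: 11 6-(benzyloxy)-3-hydroxy-7-methoxy-2H-chromen-2-one, via 3-aminocoumarin 10 (not isolated)
Conditions: 3 M aq HCl, 1,4-dioxane, reflux
Reagents that add atoms: water, O
Why: Acid hydrolysis of an enamide: the acetamide is cleaved to the 3-aminocoumarin 10, whose iminium tautomer is hydrolysed to the 2,3-dioxo compound that rests as enol 11, while the aryl benzyl ether should survive dilute aqueous acid and the lactone recloses if it opens.

Step 5
Reactants: 11 6-(benzyloxy)-3-hydroxy-7-methoxy-2H-chromen-2-one; 12 methyl but-2-ynoate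
Product: 13 methyl (2E)-3-{[6-(benzyloxy)-7-methoxy-2-oxo-2H-chromen-3-yl]oxy}but-2-enoate
Conditions: DABCO (20 mol%), MeCN, 50 °C
Reagents that add atoms: none
Why: Amine-catalysed oxa-Michael addition of an acidic, phenol-like enol to the β carbon of an ynoate; oxygen is expected to react in preference to C4 because O-addition keeps the conjugated coumarin, and the E isomer (aryloxy trans to the ester, methyl cis to it) is the thermodynamic product under the reversible amine conditions.

Step 6
Reactants: 13 methyl (2E)-3-{[6-(benzyloxy)-7-methoxy-2-oxo-2H-chromen-3-yl]oxy}but-2-enoate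
Product: 14 (1Z)-3-{[6-(benzyloxy)-7-methoxy-2-oxo-2H-chromen-3-yl]oxy}-1-methoxy-1-[(trimethylsilyl)oxy]buta-1,3-diene
Conditions: TMSCl, then LiN(i-Pr)2 (LDA), THF, −78 °C; non-aqueous work-up, used crude
Reagents that add atoms: chlorotrimethylsilane (TMSCl), C[Si](C)(C)Cl
Why: Vinylogous (γ) deprotonation of a β-oxycrotonate by LDA, directed by the ester carbonyl to the cis methyl group, with O-silylation of the dienolate by the TMSCl already present (formation of a Brassard-type mixed vinylketene acetal); at −78 °C the amide base should not add to the coumarin lactone, as in the γ-lithiation of 4-methylcoumarins.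

Step 7
Reactants: 15 prop-2-yn-1-ol (propargyl alcohol)
Product: 16 propynal
Conditions: CrO3, H2SO4, H2O, 2-10 °C, reduced pressure (product distilled into cold traps), used fresh
Reagents that add atoms: none
Why: Chromic acid oxidation of a primary propargylic alcohol; the volatile ynal is swept out of the acidic oxidant under reduced pressure as it forms, which prevents over-oxidation and polymerisation.

Step 8
Reactants: 14 (1Z)-3-{[6-(benzyloxy)-7-methoxy-2-oxo-2H-chromen-3-yl]oxy}-1-methoxy-1-[(trimethylsilyl)oxy]buta-1,3-diene; 16 propynal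
Product: 19 4-{[6-(benzyloxy)-7-methoxy-2-oxo-2H-chromen-3-yl]oxy}-2-hydroxybenzaldehyde, via cyclohexa-1,4-diene cycloadduct 17 (not isolated), via aryl trimethylsilyl ether 18 (not isolated)
Conditions: PhMe, −20 °C to rt, under argon, acid-free; then 1 M HCl, THF, rt
Reagents that add atoms: none
Why: Diene 14 is a mixed vinylketene acetal whose HOMO coefficient is largest at the unsubstituted terminus C4, so it should add to the electron-poor triple bond of propynal in a strongly polarised, asynchronous Diels-Alder reaction (at the stepwise limit a Mukaiyama-Michael addition followed by closure of the allenolate onto the oxocarbenium carbon). The closest known reaction type is the benzannulation of 1-alkoxy-1-silyloxy-3-oxybutadienes with propiolates and ynones, which gives salicylate-type arenes. The one ring closed is the benzene ring of coumarin B, by an intermolecular [4+2] closure that forms C5'-C6' (diene C4 to the alkyne β carbon) and C4a'-C8a' (ketal carbon to the alkyne α carbon); 1,4-elimination of methanol from 17 then aromatises the ring and dilute acid removes silicon from 18. No stereocentre survives, since the ketal carbon of 17 forms as a racemate and becomes the sp2 carbon C8a'. The step needs regioselectivity (formyl ortho to the ketal carbon and para to the aryloxy carbon), which the donor pattern of the diene and the β-electrophilic ynal secure, and periselectivity for the triple bond over the formyl group, which the absence of any Lewis acid and the low temperature should secure because the uncatalysed carbonyl is a poor heterodienophile.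

Step 9
Reactants: 19 4-{[6-(benzyloxy)-7-methoxy-2-oxo-2H-chromen-3-yl]oxy}-2-hydroxybenzaldehyde; 20 ethyl (triphenylphosphoranylidene)acetate
Product: 22 6-(benzyloxy)-7-methoxy-3-[(2-oxo-2H-chromen-7-yl)oxy]-2H-chromen-2-one, via (E)-2-hydroxycinnamate 21 (not isolated)
Conditions: PhNEt2, reflux (ca. 215 °C)
Reagents that add atoms: none
Why: Wittig olefination with a stabilised ylide gives the (E)-2-hydroxycinnamate 21, which at the reflux temperature of N,N-diethylaniline isomerises about the double bond and lactonises with loss of ethanol (one-pot Wittig-lactonisation coumarin synthesis), closing the pyranone of B without acid or base that could open the lactone of A.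

Step 10
Reactants: 22 6-(benzyloxy)-7-methoxy-3-[(2-oxo-2H-chromen-7-yl)oxy]-2H-chromen-2-one
Product: 23 6-hydroxy-7-methoxy-3-[(2-oxo-2H-chromen-7-yl)oxy]-2H-chromen-2-one
Conditions: BCl3, C6HMe5, CH2Cl2, −78 °C; then H2O
Reagents that add atoms: none
Why: Lewis acid debenzylation of an aryl benzyl ether: BCl3 ionises the O-benzyl bond at −78 °C and pentamethylbenzene traps the benzyl cation by Friedel-Crafts alkylation, so the aryl methyl ether, the diaryl ether, both lactones and both C3=C4 double bonds (which hydrogenolysis could reduce) should stay intact.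

**Compound list**

1 | 4-(benzyloxy)-3-methoxybenzaldehyde (O-benzylvanillin) | COc1cc(C=O)ccc1OCc1ccccc1 | starting material
2 | 4-(benzyloxy)-3-methoxyphenyl formate | COc1cc(OC=O)ccc1OCc1ccccc1 | intermediate
3 | 4-(benzyloxy)-3-methoxyphenol | COc1cc(O)ccc1OCc1ccccc1 | intermediate
4 | 4-(benzyloxy)-2-(hydroxymethyl)-5-methoxyphenol | COc1cc(O)c(CO)cc1OCc1ccccc1 | intermediate
5 | 5-(benzyloxy)-2-hydroxy-4-methoxybenzaldehyde | COc1cc(O)c(C=O)cc1OCc1ccccc1 | intermediate
6 | N-acetylglycine | CC(=O)NCC(=O)O | starting material
7 | 2-methyl-1,3-oxazol-5(4H)-one | CC1=NCC(=O)O1 | intermediate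
8 | (4Z)-4-[5-(benzyloxy)-2-hydroxy-4-methoxybenzylidene]-2-methyl-1,3-oxazol-5(4H)-one | CC1=N/C(=C\c2cc(OCc3ccccc3)c(OC)cc2O)C(=O)O1 | intermediate
9 | N-[6-(benzyloxy)-7-methoxy-2-oxo-2H-chromen-3-yl]acetamide | CC(=O)Nc1cc2cc(OCc3ccccc3)c(OC)cc2oc1=O | intermediate
10 | 3-amino-6-(benzyloxy)-7-methoxy-2H-chromen-2-one | Nc1cc2cc(OCc3ccccc3)c(OC)cc2oc1=O | intermediate
11 | 6-(benzyloxy)-3-hydroxy-7-methoxy-2H-chromen-2-one | Oc1cc2cc(OCc3ccccc3)c(OC)cc2oc1=O | intermediate
12 | methyl but-2-ynoate | CC#CC(=O)OC | starting material
13 | methyl (2E)-3-{[6-(benzyloxy)-7-methoxy-2-oxo-2H-chromen-3-yl]oxy}but-2-enoate | COC(=O)/C=C(\C)Oc1cc2cc(OCc3ccccc3)c(OC)cc2oc1=O | intermediate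
14 | (1Z)-3-{[6-(benzyloxy)-7-methoxy-2-oxo-2H-chromen-3-yl]oxy}-1-methoxy-1-[(trimethylsilyl)oxy]buta-1,3-diene | C=C(Oc1cc2cc(OCc3ccccc3)c(OC)cc2oc1=O)/C=C(/OC)O[Si](C)(C)C | intermediate
15 | prop-2-yn-1-ol (propargyl alcohol) | C#CCO | starting material
16 | propynal | C#CC=O | intermediate
17 | 4-{[6-(benzyloxy)-7-methoxy-2-oxo-2H-chromen-3-yl]oxy}-6-methoxy-6-[(trimethylsilyl)oxy]cyclohexa-1,4-diene-1-carbaldehyde (racemic) | O=CC1=CCC(Oc2cc3cc(OCc4ccccc4)c(OC)cc3oc2=O)=CC1(OC)O[Si](C)(C)C | intermediate
18 | 4-{[6-(benzyloxy)-7-methoxy-2-oxo-2H-chromen-3-yl]oxy}-2-[(trimethylsilyl)oxy]benzaldehyde | O=Cc1ccc(Oc2cc3cc(OCc4ccccc4)c(OC)cc3oc2=O)cc1O[Si](C)(C)C | intermediate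
19 | 4-{[6-(benzyloxy)-7-methoxy-2-oxo-2H-chromen-3-yl]oxy}-2-hydroxybenzaldehyde | O=Cc1ccc(Oc2cc3cc(OCc4ccccc4)c(OC)cc3oc2=O)cc1O | intermediate
20 | ethyl (triphenylphosphoranylidene)acetate | CCOC(=O)C=P(c1ccccc1)(c1ccccc1)c1ccccc1 | starting material
21 | ethyl (2E)-3-(4-{[6-(benzyloxy)-7-methoxy-2-oxo-2H-chromen-3-yl]oxy}-2-hydroxyphenyl)prop-2-enoate | CCOC(=O)/C=C/c1ccc(Oc2cc3cc(OCc4ccccc4)c(OC)cc3oc2=O)cc1O | intermediate
22 | 6-(benzyloxy)-7-methoxy-3-[(2-oxo-2H-chromen-7-yl)oxy]-2H-chromen-2-one | COc1cc2oc(=O)c(Oc3ccc4ccc(=O)oc4c3)cc2cc1OCc1ccccc1 | intermediate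
23 | 6-hydroxy-7-methoxy-3-[(2-oxo-2H-chromen-7-yl)oxy]-2H-chromen-2-one | COc1cc2oc(=O)c(Oc3ccc4ccc(=O)oc4c3)cc2cc1O | target

**Step count**

Total step count: 10
Longest linear sequence: 9 steps (steps 1 to 6 and 8 to 10, from compound 1)

**Steps most likely to fail**

1. Step 8 (key step). The diene may attack the formyl carbon (vinylogous Mukaiyama aldol or hetero-Diels-Alder reaction) instead of the triple bond, propynal may polymerise, or traces of acid may protonate the ketene acetal back to 13 before cycloaddition. The fallback gives up the cycloaddition and closes the pyranone of A last, onto a finished aryl ether. It sets out from 5 and returns at 22. Commercial 7-hydroxycoumarin is alkylated with tert-butyl bromoacetate (K2CO3, acetone, reflux) to tert-butyl [(2-oxo-2H-chromen-7-yl)oxy]acetate F1. TFA in CH2Cl2 frees [(2-oxo-2H-chromen-7-yl)oxy]acetic acid F2. A Perkin-Oglialoro condensation of F2 with salicylaldehyde 5 (Ac2O, Et3N, 120 °C) should then give the 3-aryloxycoumarin 22 directly.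

2. Step 6. The lithium amide or the dienolate may add to the coumarin of A (1,2- or 1,4-addition), or the silyl ketene acetal may hydrolyse during the non-aqueous isolation, so that no intact diene reaches step 8. The fallback makes the ether by copper-mediated O-arylation of the enol. It sets out from 11 and returns at 22. 7-Hydroxycoumarin is converted (Tf2O, pyridine, CH2Cl2, 0 °C) into 2-oxo-2H-chromen-7-yl trifluoromethanesulfonate F3. Miyaura borylation (B2pin2, PdCl2(dppf), KOAc, dioxane, 80 °C) gives 7-(4,4,5,5-tetramethyl-1,3,2-dioxaborolan-2-yl)-2H-chromen-2-one F4. Chan-Lam-Evans coupling of F4 with 11 (Cu(OAc)2, pyridine, B(OH)3, 4 Å molecular sieves, MeCN, air, 60 °C) should give 22.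

3. Step 5. Conjugate addition to the β-methyl ynoate may be slow, and the ambident enol may alkylate at C4 instead of oxygen. The fallback replaces the catalytic addition by a vinylic addition-elimination. It sets out from 11 and returns at 13. Commercial (2E)-3-chlorobut-2-enoic acid is esterified (MeOH, H2SO4 cat., reflux) to methyl (2E)-3-chlorobut-2-enoate F5. The potassium salt of 11 (K2CO3, DMF, 60 °C) displaces chloride from F5 with retention of the alkene geometry to give 13.

**Further compounds**

F1 | step 8 | tert-butyl [(2-oxo-2H-chromen-7-yl)oxy]acetate | CC(C)(C)OC(=O)COc1ccc2ccc(=O)oc2c1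
F2 | step 8 | [(2-oxo-2H-chromen-7-yl)oxy]acetic acid | OC(=O)COc1ccc2ccc(=O)oc2c1
F3 | step 6 | 2-oxo-2H-chromen-7-yl trifluoromethanesulfonate | O=c1ccc2ccc(OS(=O)(=O)C(F)(F)F)cc2o1
F4 | step 6 | 7-(4,4,5,5-tetramethyl-1,3,2-dioxaborolan-2-yl)-2H-chromen-2-one | CC1(C)OB(c2ccc3ccc(=O)oc3c2)OC1(C)C
F5 | step 5 | methyl (2E)-3-chlorobut-2-enoate | COC(=O)/C=C(\C)Cl
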